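# Proposed synthesis of CNP0268004.1 through a cyclobutadiene double bromolactonisation

Atom labels used throughout: ring A is the butyl-bearing butenolide (O1, C2 carbonyl, C3, C4, spiro C5); ring B is the acetoxybutyl-bearing butenolide (same atoms primed); ring C is the cyclobutane C5–C6–C6′–C5′; Cα is the first side-chain carbon on C3′.

## Analysis of the target

The target is a dispiro compound. Cyclobutane ring C carries, on its two adjacent quaternary carbons C5 and C5′, the spiro junctions to two 4-bromo-3-alkylbut-2-en-4-olides (ring A with butyl on C3, ring B with (R)-1-acetoxybutyl on C3′), and one bromine on each of C6 and C6′. There are five stereocentres, four contiguous on ring C and one at Cα. On ring C the two lactone oxygens are trans, the two bromines are trans, and each bromine is anti to the lactone oxygen on the neighbouring spiro carbon. Without the acetoxy group the core therefore has a C2 axis through the midpoints of C5–C5′ and C6–C6′ (5S,6S,11R,12R in dispiro[4.0.4.2]dodecane numbering); the (R)-acetoxy group at Cα is the only element that breaks this symmetry. The sensitive groups are the two β-bromobutenolides (vinylogous acyl bromides, substituted at C4 by amines, hydroxide or thiolates through addition–elimination), the two secondary bromides on the strained ring (elimination with base) and the allylic acetate. The synthesis is hard because two adjacent fully substituted spiro carbons and two bromomethine carbons must be set on one four-membered ring in one absolute configuration, and because the two halves differ by a single remote oxygen. The strategy rests on the fact that every carbon of ring C bears exactly one heteroatom and that the pairs C6–Br/C5–O1 and C6′–Br/C5′–O1′ are anti. This is the pattern left when Br+ and a carboxylate add anti across each double bond of a cyclobuta-1,3-diene that carries two 3-bromoacrylic acid arms on neighbouring carbons, each carboxyl held cis to the four-membered ring.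

## Retrosynthetic reasoning

**18 back to 13 (acetate and Cα–O bond).** The acetate C–O bond and then the Cα–O bond are cut first, because removing the oxygen at Cα turns the target into the C2-symmetric 13. In 13 the two butyl groups are homotopic, so functionalising either gives the same constitution, and the only unsymmetrical element is added after the difficult core exists. Forward, the four Cα–H bonds are the only allylic C–H bonds and are addressed by radical bromination (14) and solvolysis (15). Substitution at this allylic centre cannot be trusted to give one epimer. The configuration is therefore set separately: both epimers are oxidised to ketone 16, which is reduced under reagent control to the (R)-alcohol 17 and acetylated to 18.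

**13 back to 10 (key disconnection).** The four bonds O1–C5, C6–Br, O1′–C5′ and C6′–Br are cut together. They are all the heteroatom bonds of ring C, and their anti relationships are exactly those of two anti additions. The cut returns the cyclobutadiene diacid 11, in which all four ring carbons are sp2 and no stereocentre remains. Two rings and four stereocentres are gained in one operation from a symmetric precursor. Diene 11 cannot be stored, so the real precursor is its tricarbonyliron complex 10. Forward, the step has to do the following:
- remove iron oxidatively with a tetravalent cerium salt;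
- hand the first electrophilic bromine to C6 of the freed diene on one enantiotopic face and let carboxylate A close on C5 from the other face (monolactone 12);
- then add the second bromine to C6′ anti to the first, with closure of carboxylate B on C5′.

Two points of the design are fixed here. A free chiral amine would be oxidised by tetravalent cerium, so the chiral base is used in full equivalent as the ammonium salt of the diacid, with a lipophilic cerium salt in a non-polar medium. The bromine transfer is intermolecular, so what must be kept dilute is the free diene; this is done by slow release into an excess of the bromine donor.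

**10 back to 7 (functional groups of the arms).** The acids come from tert-butyl esters 9 by acidolysis, because hydroxide would substitute the vinylic bromine. The C4–Br bonds come from C4–OTf bonds of 8 by nickel-catalysed halide exchange with retention. The enol triflates come from bis(β-keto ester) 7. The forward triflation must give the (E) geometry (triflate trans to ester, four-membered ring cis to ester), since only this geometry lets the carboxyl reach C5; it is obtained from the non-chelated enolate.

**7 back to 4, 6 and 5 (C3–C4 and C3′–C4′).** Both arm carbon–carbon bonds are cut in a crossed Claisen sense. The diester complex 4 has no α-hydrogen and accepts two equivalents of the enolate of tert-butyl hexanoate 6, which brings C2, C3 and the butyl group of each ring in one step. Ester 6 is made from acid chloride 5.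

**4 back to 1 and 2 (ring C carbons).** The complexed cyclobutadiene comes from dichlorocyclobutene 3 by dehalogenative complexation. Compound 3 is the [2+2] photoadduct of alkyne diester 1 and dichloroethene 2, so the four ring carbons and the two arm attachment points come from two commodity chemicals.

## Alternatives that were turned down

**Alternative 1: ring C by ring contraction of a tartrate-derived sulfone.**
- Disconnection: the C6=C6′ bond of cyclobutene A1, dimethyl (1R,2R)-1,2-bis(tert-butyldimethylsilyloxy)cyclobut-3-ene-1,2-dicarboxylate, is the last ring bond formed. Its two quaternary carbinol carbons (the future C5 and C5′) come from the chiral-pool diester A3 (dimethyl L-tartrate).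
- Key step: Ramberg–Bäcklund contraction of thiolane dioxide A2 (α-halogenation in the flask, 1,3-elimination to the episulfone, cheletropic loss of the sulfonyl bridge).
- For: the absolute configuration and the trans relation of the two C–O bonds are bought from A3. On enantiocontrol this is stronger than the chosen key step, which relies on face selection on a fleeting diene.
- Against: A2 requires both carbinol carbons of A3 to be alkylated to quaternary centres and bridged through sulfur. Contracting a five-membered sulfone to a cyclobutene flanked by two quaternary carbons is at the limit of the reaction. After A1 both butenolides must still be built on hindered tertiary oxygens, and since the two ester/ether pairs of A1 are homotopic, two different rings again need a statistical differentiation. The final dibromination of C6=C6′ can give two trans-dibromides (bromine anti or syn to the neighbouring oxygen) with nothing in the mechanism to choose between them.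
- Comparison: the chosen route fixes each bromine anti to its oxygen through the stereospecificity of bromolactonisation and closes rings A and B in the same step. Alternative 1 would need roughly twice as many steps after its key step.

**Alternative 2: C5–C5′ by photoclosure of a pyrone.**
- Disconnection: the C5–C5′ bond is formed by 4π electrocyclisation of pyrone A5 (methyl 3-(hexanoyloxy)-2-oxo-2H-pyran-6-carboxylate) between the ring carbons that carry the acyloxy group and the ester.
- Key step: irradiation near 300 nm at low temperature gives the bicyclic β-lactone A4, methyl 4-(hexanoyloxy)-3-oxo-2-oxabicyclo[2.2.0]hex-5-ene-1-carboxylate. The hexanoyl group supplies C2, C3 and the butyl group of ring A, and the β-lactone carbonyl becomes C4.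
- For: the cis fusion of the two four-membered rings in A4 forces the two oxygens on the new bond to opposite faces of the cyclobutene, which is at least as secure as two anti additions. The two oxygens are differentiated from the start, which suits the unsymmetrical target better than the chosen route. A5 is short to make.
- Against: closure of the planar, achiral A5 gives the racemate, and there is no handle for enantiocontrol. Photoisomers of this kind revert thermally, decarboxylate on further irradiation, and carry a β-lactone that is opened by the nucleophiles needed later. Ring A must be made by an intramolecular Claisen-type acyl transfer that opens the β-lactone, ring B must be built from the ester, and the bromines must then be added across the cyclobutene with the same unsolved anti/syn question as in alternative 1.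
- Comparison: the route would be longer, racemic, and would leave the bromine stereochemistry to chance, whereas the chosen step sets it mechanistically.

**Alternative 3: acetylene [2+2] across a bifuranylidene dione.**
- Disconnection: C5–C6 and C5′–C6′ are formed by [2+2] photocycloaddition of A8 (acetylene) across the central double bond of the (E)-bifuranylidene dione A7.
- Key step: triplet-sensitised irradiation gives the dispiro cyclobutene A6 (the target lacking the two ring bromines), which is then dibrominated.
- For: this is the most convergent plan for the real, unsymmetrical target. Two different butenolide halves, one already carrying the (R)-acetoxybutyl group, are joined, so no late C–H oxygenation and no statistical step are needed. On this point it is stronger than the chosen route.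
- Against: the tetrasubstituted C5=C5′ bond of A7 must be made (E)-selectively by cross-coupling two different γ-carbons, where homocoupling competes. Triplet excitation isomerises that bond, and the addition runs through a 1,4-biradical, so the trans relation of O1 and O1′ is not guaranteed. A8 is a poor triplet partner, and A6 can absorb and react again. The only stereocentre in A7 is remote, so its two faces are not differentiated and two core diastereomers are expected. The dibromination of A6 then faces the anti/syn problem once more.
- Comparison: the chosen route gives up convergence at Cα (three extra steps) and gains in return all four core stereocentres with their relative configuration fixed by mechanism.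

Key step: step 8

Assumption: the chiral base in step 8 is used as the pseudo-enantiomer that delivers the configuration drawn.

## Route

Step 1
Reactants: 1 dimethyl acetylenedicarboxylate; 2 (E)-1,2-dichloroethene
Product: 3 dimethyl 3,4-dichlorocyclobut-1-ene-1,2-dicarboxylate (mixture of cis and trans dichlorides)
Conditions: hν (medium-pressure Hg lamp, Pyrex filter), acetophenone (sensitiser), 2 (10 equiv) in MeCN, 0 °C, stopped at partial conversion
Reagents that add atoms: none
Why: Sensitised [2+2] photocycloaddition of an acetylenic diester to a haloalkene, with the alkene in large excess so that the excited ynoate is trapped before it oligomerises; the cis/trans ratio of the chlorines is irrelevant because both are removed in step 2, and stopping early limits a second addition to the product.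

Step 2
Reactants: 3 dimethyl 3,4-dichlorocyclobut-1-ene-1,2-dicarboxylate
Product: 4 tricarbonyl(η4-dimethyl cyclobuta-1,3-diene-1,2-dicarboxylate)iron
Conditions: Fe2(CO)9 (2.5 equiv), toluene, 50 °C
Reagents that add atoms: diiron nonacarbonyl Fe2(CO)9, [Fe].[Fe].[C-]#[O+].[C-]#[O+].[C-]#[O+].[C-]#[O+].[C-]#[O+].[C-]#[O+].[C-]#[O+].[C-]#[O+].[C-]#[O+]
Why: Dehalogenative complexation of a 3,4-dihalocyclobutene: zerovalent iron removes both chlorines as FeCl2 and the diene is trapped at once as its stable 18-electron Fe(CO)3 complex; the esters are spectators.

Step 3
Reactants: 5 hexanoyl chloride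
Product: 6 tert-butyl hexanoate
Conditions: LiOC(CH3)3 (1.05 equiv), THF, 0 → 23 °C
Reagents that add atoms: lithium tert-butoxide, CC(C)(C)[O-].[Li+]
Why: Acylation of an alkoxide by an acid chloride; the tert-butyl ester is chosen because its lithium enolate does not self-condense at low temperature and because it is later removed by acid and not by hydroxide.

Step 4
Reactants: 4 tricarbonyl(η4-dimethyl cyclobuta-1,3-diene-1,2-dicarboxylate)iron; 6 tert-butyl hexanoate
Product: 7 tricarbonyl{η4-di-tert-butyl 2,2′-[cyclobuta-1,3-diene-1,2-diyldi(carbonyl)]dihexanoate}iron (mixture of diastereomers and enol forms)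
Conditions: LiN(i-Pr)2 (5.2 equiv), 6 (5 equiv), THF, −78 °C; then 4, −78 → −30 °C; aq. NH4Cl
Reagents that add atoms: none
Why: Crossed Claisen condensation in which 4 has no α-hydrogen, so only the preformed enolate of 6 can be the donor, and excess enolate deprotonates each β-keto ester as it forms and so protects it from a second addition. Ring closure between the two arms is disfavoured because exocyclic bonds on a four-membered ring diverge by about 90°.

Step 5
Reactants: 7 bis(β-keto ester) complex
Product: 8 tricarbonyl{η4-di-tert-butyl (2E,2′E)-3,3′-(cyclobuta-1,3-diene-1,2-diyl)bis[2-butyl-3-(trifluoromethylsulfonyloxy)prop-2-enoate]}iron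
Conditions: (CF3SO2)2O (3 equiv), 25% aq. (CH3)4NOH (6 equiv), toluene, 0 °C, vigorous stirring
Reagents that add atoms: trifluoromethanesulfonic anhydride, O=S(=O)(OS(=O)(=O)C(F)(F)F)C(F)(F)F
Why: O-Sulfonylation of a β-keto ester enolate under non-chelating two-phase conditions: with a tetraalkylammonium counter-ion no metal bridges the two oxygens, so the enolate adopts the dipole-minimised geometry with the enolate oxygen trans to the ester, which also keeps the bulky complexed ring away from the butyl group. This geometry is frozen as the (E)-triflate, and the α-stereocentres of 7 disappear.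

Step 6
Reactants: 8 bis[(E)-enol triflate] complex
Product: 9 tricarbonyl{η4-di-tert-butyl (2E,2′E)-3,3′-(cyclobuta-1,3-diene-1,2-diyl)bis(3-bromo-2-butylprop-2-enoate)}iron
Conditions: Ni(OAc)2·4H2O (10 mol%), cycloocta-1,5-diene (30 mol%), Zn (20 mol%), LiBr (4 equiv), N,N-dimethylacetamide/THF (3:1), 23 °C
Reagents that add atoms: lithium bromide, [Li+].[Br-]
Why: Nickel-catalysed halide exchange of enol triflates (oxidative addition of C–OTf to zerovalent nickel formed in the flask, triflate/bromide exchange, C–Br reductive elimination) runs at room temperature with retention of alkene geometry; none of the reagents is an oxidant, so the Fe(CO)3 unit should be untouched.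

Step 7
Reactants: 9 bis[(E)-bromoacrylate] di-tert-butyl ester complex
Product: 10 tricarbonyl[η4-(2E,2′E)-3,3′-(cyclobuta-1,3-diene-1,2-diyl)bis(3-bromo-2-butylprop-2-enoic acid)]iron
Conditions: CF3CO2H/CH2Cl2 (1:4), 0 → 23 °C
Reagents that add atoms: none
Why: Acidolysis of tert-butyl esters with loss of isobutene; it avoids hydroxide, which would attack the β-bromoacrylate by addition–elimination, and neither the vinylic bromides nor the electron-poor Fe(CO)3 complex should be affected by the acid.

Step 8
Reactants: 10 tricarbonyliron complex of the cyclobutadiene diacid
Product: 13 (5S,6S,11R,12R)-4,10,11,12-tetrabromo-3,9-dibutyl-1,7-dioxadispiro[4.0.4.2]dodeca-3,9-diene-2,8-dione, via free cyclobutadiene diacid 11 (not isolated), via bromocyclobutene monolactone acid 12 (not isolated)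
Conditions: (DHQD)2PHAL or (DHQ)2PHAL [hydroquinidine or hydroquinine 1,4-phthalazinediyl diether, C48H54N6O4] (1.05 equiv of the one that furnishes the enantiomer drawn, premixed with 10), NBS (2.4 equiv), CH2Cl2/toluene (1:1), 0.002 M in 10, −20 °C, dark; (n-Bu4N)2Ce(NO3)6 (3.3 equiv, made beforehand from (NH4)2Ce(NO3)6 and n-Bu4NHSO4) in CH2Cl2 by syringe pump over 4 h; aq. Na2S2O3
Reagents that add atoms: N-bromosuccinimide, O=C1CCC(=O)N1Br
Why: Proposed new method: tetravalent cerium removes the iron from 10 by outer-sphere oxidation (three electrons per iron), the established way to set cyclobutadienes free, and diene 11 is born inside the ion pair with the doubly protonated alkaloid dimer, so that NBS, activated by hydrogen bonding to the ammonium site, should deliver the first bromine to the unsubstituted carbon C6 on one enantiotopic face. The resulting tertiary cyclobutenyl cation, bridged by the new bromine, is closed by carboxylate A at C5 from the opposite face (5-exo-trig, O1–C5) to give 12, so the absolute configuration of C6 and C5 is set by the chiral base and their relative configuration by anti addition. In 12 the remaining C5′=C6′ bond is the terminus of a (Z)-2,4-dienoic acid, a substrate class known to undergo bromolactonisation to 5-(bromoalkyl)butenolides; bromine should enter at C6′ on the face that carries H on C6 and O1 on C5, away from the C6 bromine and from C4, and carboxylate B closes on C5′ anti to it (5-exo-trig, O1′–C5′), so C6′ and C5′ are set by the substrate and both the bromines and the lactone oxygens end up trans. The closest known reactions are the oxidative release of cyclobutadiene from its Fe(CO)3 complex with capture by halogen to give trans-3,4-dihalocyclobutenes, and alkaloid-mediated asymmetric bromolactonisation of unsaturated acids; new is their combination on a transient antiaromatic diene. Capture must beat dimerisation of 11, which is second order in 11 and is suppressed by releasing it slowly into an excess of NBS at high dilution. Bromine must enter at C6 and not at C5, which the arm on C5 secures by hindrance and by stabilising the cation, and five-ring closure at C5 must beat six-ring closure of carboxylate B at C6′, which is favoured because the charge sits at the tertiary terminus and arm A reaches C5 perpendicular to ring C without strain. The base is used in full equivalent as its salt because free tertiary amine would be oxidised by tetravalent cerium, and the lipophilic cerium salt permits a non-polar medium in which the ion pair stays tight.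

Step 9
Reactants: 13 C2-symmetric dispiro tetrabromide
Product: 14 Cα-bromide of 13 [one butyl group converted into 1-bromobutyl; both Cα epimers]
Conditions: NBS (0.8 equiv), 2,2′-azobis(2-methylpropionitrile) (5 mol%), PhCF3, 80 °C; unreacted 13 recycled
Reagents that add atoms: N-bromosuccinimide, O=C1CCC(=O)N1Br
Why: Wohl–Ziegler bromination: the only allylic C–H bonds of 13 are the four at Cα and its symmetry-related carbon, which are pairwise homotopic through the C2 axis, so monobromination gives one constitution; the Cα configuration is not controlled and need not be, since it is erased in step 11. Side-chain bromination of this kind is known for simple 3-alkyl-4-bromobutenolides.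

Step 10
Reactants: 14 Cα-bromide (epimers)
Product: 15 Cα-alcohol [one butyl group of 13 converted into 1-hydroxybutyl; both Cα epimers]
Conditions: Ag2CO3 (1.5 equiv), acetone/H2O (4:1), 23 °C, dark
Reagents that add atoms: water, O
Why: Silver-assisted solvolysis of the allylic bromide, in which silver pulls the bromide while water at high concentration attacks Cα, the less hindered allyl terminus that keeps C3′=C4′ conjugated with the lactone; the cyclobutyl and vinylic bromides should not ionise under these conditions.

Step 11
Reactants: 15 Cα-alcohol (epimers)
Product: 16 Cα-ketone [one butyl group of 13 converted into butanoyl]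
Conditions: Dess–Martin periodinane (1.5 equiv), CH2Cl2, 0 → 23 °C
Reagents that add atoms: none
Why: Dess–Martin oxidation of a secondary allylic alcohol under neutral, non-nucleophilic conditions; both epimers converge on one ketone, and no aqueous base is used that could displace the C4′ bromine of this doubly activated alkene.

Step 12
Reactants: 16 Cα-ketone
Product: 17 (R)-Cα-alcohol [one butyl group of 13 converted into (1R)-1-hydroxybutyl]
Conditions: (S)-Me-CBS oxazaborolidine (C18H20BNO, 0.3 equiv), BH3·S(CH3)2 (0.7 equiv), THF, −30 °C; CH3OH quench
Reagents that add atoms: none
Why: Corey–Bakshi–Shibata reduction: the ketone binds the ring boron anti to its larger substituent, here the fully substituted alkenyl carbon C3′, and hydride is delivered in the same sense as acetophenone to (R)-1-phenylethanol with the (S)-catalyst, so the new stereocentre at Cα is set (R) by the reagent. Catalysed 1,2-addition at low temperature should outrun conjugate reduction, and the lactones are inert to borane at this temperature.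

Step 13
Reactants: 17 (R)-Cα-alcohol
Product: 18 (1R)-1-[(5S,6S,11R,12R)-4,10,11,12-tetrabromo-9-butyl-2,8-dioxo-1,7-dioxadispiro[4.0.4.2]dodeca-3,9-dien-3-yl]butyl acetate (the target)
Conditions: (CH3CO)2O (1.5 equiv), Sc(OSO2CF3)3 (1 mol%), MeCN, −20 °C
Reagents that add atoms: acetic anhydride, CC(=O)OC(C)=O
Why: Lewis-acid-catalysed O-acetylation, chosen over amine-mediated acylation because nucleophilic amines substitute 4-bromobutenolides by addition–elimination; the Cα–O bond is not broken, so the (R) configuration is retained.

## Compound list

1 | dimethyl acetylenedicarboxylate | COC(=O)C#CC(=O)OC | starting material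
2 | (E)-1,2-dichloroethene | Cl/C=C/Cl | starting material
3 | dimethyl 3,4-dichlorocyclobut-1-ene-1,2-dicarboxylate (cis/trans mixture) | COC(=O)C1=C(C(=O)OC)C(Cl)C1Cl | intermediate
4 | tricarbonyl(η4-dimethyl cyclobuta-1,3-diene-1,2-dicarboxylate)iron | COC(=O)C1=C(C=C1)C(=O)OC.[Fe].[C-]#[O+].[C-]#[O+].[C-]#[O+] | intermediate
5 | hexanoyl chloride | CCCCCC(Cl)=O | starting material
6 | tert-butyl hexanoate | CCCCCC(=O)OC(C)(C)C | intermediate
7 | tricarbonyl{η4-di-tert-butyl 2,2′-[cyclobuta-1,3-diene-1,2-diyldi(carbonyl)]dihexanoate}iron (diastereomer mixture) | CCCCC(C(=O)OC(C)(C)C)C(=O)C1=C(C=C1)C(=O)C(CCCC)C(=O)OC(C)(C)C.[Fe].[C-]#[O+].[C-]#[O+].[C-]#[O+] | intermediate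
8 | tricarbonyl{η4-di-tert-butyl (2E,2′E)-3,3′-(cyclobuta-1,3-diene-1,2-diyl)bis[2-butyl-3-(trifluoromethylsulfonyloxy)prop-2-enoate]}iron | CCCC/C(C(=O)OC(C)(C)C)=C(\OS(=O)(=O)C(F)(F)F)C1=C(C=C1)/C(OS(=O)(=O)C(F)(F)F)=C(\C(=O)OC(C)(C)C)CCCC.[Fe].[C-]#[O+].[C-]#[O+].[C-]#[O+] | intermediate
9 | tricarbonyl{η4-di-tert-butyl (2E,2′E)-3,3′-(cyclobuta-1,3-diene-1,2-diyl)bis(3-bromo-2-butylprop-2-enoate)}iron | CCCC/C(C(=O)OC(C)(C)C)=C(\Br)C1=C(C=C1)/C(Br)=C(\C(=O)OC(C)(C)C)CCCC.[Fe].[C-]#[O+].[C-]#[O+].[C-]#[O+] | intermediate
10 | tricarbonyl[η4-(2E,2′E)-3,3′-(cyclobuta-1,3-diene-1,2-diyl)bis(3-bromo-2-butylprop-2-enoic acid)]iron | CCCC/C(C(=O)O)=C(\Br)C1=C(C=C1)/C(Br)=C(\C(=O)O)CCCC.[Fe].[C-]#[O+].[C-]#[O+].[C-]#[O+] | intermediate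
11 | (2E,2′E)-3,3′-(cyclobuta-1,3-diene-1,2-diyl)bis(3-bromo-2-butylprop-2-enoic acid), free diene formed in the flask, not isolated | CCCC/C(C(=O)O)=C(\Br)C1=C(C=C1)/C(Br)=C(\C(=O)O)CCCC | intermediate
12 | (2E)-3-bromo-2-butyl-3-[(3S,4S)-3,8-dibromo-7-butyl-6-oxo-5-oxaspiro[3.4]octa-1,7-dien-1-yl]prop-2-enoic acid (ring A closed, C6–Br anti to O1, C5′=C6′ retained), formed in the flask, not isolated | CCCCC1=C(Br)[C@@]2(OC1=O)[C@@H](Br)C=C2/C(Br)=C(\C(=O)O)CCCC | intermediate
13 | (5S,6S,11R,12R)-4,10,11,12-tetrabromo-3,9-dibutyl-1,7-dioxadispiro[4.0.4.2]dodeca-3,9-diene-2,8-dione | CCCCC1=C(Br)[C@@]2(OC1=O)[C@@H](Br)[C@H](Br)[C@@]21OC(=O)C(CCCC)=C1Br | intermediate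
14 | 13 with one butyl group replaced by 1-bromobutyl (both Cα epimers) | CCCCC1=C(Br)[C@@]2(OC1=O)[C@@H](Br)[C@H](Br)[C@@]21OC(=O)C(C(Br)CCC)=C1Br | intermediate
15 | 13 with one butyl group replaced by 1-hydroxybutyl (both Cα epimers) | CCCCC1=C(Br)[C@@]2(OC1=O)[C@@H](Br)[C@H](Br)[C@@]21OC(=O)C(C(O)CCC)=C1Br | intermediate
16 | 13 with one butyl group replaced by butanoyl | CCCCC1=C(Br)[C@@]2(OC1=O)[C@@H](Br)[C@H](Br)[C@@]21OC(=O)C(C(=O)CCC)=C1Br | intermediate
17 | 13 with one butyl group replaced by (1R)-1-hydroxybutyl | CCCCC1=C(Br)[C@@]2(OC1=O)[C@@H](Br)[C@H](Br)[C@@]21OC(=O)C([C@@H](CCC)O)=C1Br | intermediate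
18 | (1R)-1-[(5S,6S,11R,12R)-4,10,11,12-tetrabromo-9-butyl-2,8-dioxo-1,7-dioxadispiro[4.0.4.2]dodeca-3,9-dien-3-yl]butyl acetate | CCCCC1=C(Br)[C@@]2(OC1=O)[C@@H](Br)[C@H](Br)[C@@]21OC(=O)C([C@@H](CCC)OC(C)=O)=C1Br | target

## Step count and least certain steps

Total steps: 13. Longest linear sequence: 12 steps (steps 1, 2 and 4 to 13; step 3 is a one-step branch).

**Step 8 (key step, the one new method).** Most likely to go wrong:
- dimerisation of the freed diene, or its interception by nitrate, before bromine is transferred;
- consumption of the chiral base by the cerium oxidant, or a loose ion pair, so that the first bromine is delivered without face selection;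
- closure of carboxylate B at C6′ in competition with closure of carboxylate A at C5;
- entry of the second bromine syn to the first.

Fallback: the same cyclobutenyl cation is reached from a stable compound by known reactions. It sets out from 9. Oxidative demetalation with (NH4)2Ce(NO3)6 in the presence of LiBr in acetone at −20 °C (release of the diene with capture by halogen) should give the racemic trans-dibromocyclobutene di-tert-butyl ester F1. AgOSO2CF3 (1 equiv) in CH2Cl2 at −40 °C then ionises one allylic bromide, and the neighbouring tert-butyl ester closes on C5 anti to the remaining bromine with loss of isobutene, giving the racemic monolactone tert-butyl ester F2. NBS in CH2Cl2/(CF3)2CHOH effects the second bromolactonisation, again with the tert-butyl ester as oxygen nucleophile, to the racemate of 13, F3. This is resolved by preparative chromatography on a chiral stationary phase, and the route is rejoined at 13.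

**Step 5.** Most likely to go wrong: partial formation of the chelated enolate geometry, so that some arms carry the triflate cis to the ester and can never lactonise. Fallback: it sets out from 7. Tosylation with TsCl, N-methylimidazole and Et3N in CH2Cl2, a metal-free amine-mediated O-sulfonylation that is (E)-selective for α-substituted β-keto esters, should give the bis[(E)-enol tosylate] complex F4. Pd(PPh3)4-catalysed stannylation with (CH3)3SnSn(CH3)3 and LiCl in dioxane gives, with retention, the bis(alkenylstannane) complex F5. Bromodestannylation with NBS at −40 °C, again with retention, rejoins the route at 9.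

**Step 6.** Most likely to go wrong: slow oxidative addition at the hindered, fully substituted triflate, and loss of alkene geometry while the alkenylnickel intermediate, which carries an acyl group in the β-position, waits for reductive elimination. Fallback: the exchange is postponed until the iron has left and the double bond is locked in a ring. It sets out from 8. CF3CO2H gives the bis(triflate) diacid complex F6, the conditions of step 8 give the dispiro bis(4-triflyloxybutenolide) F7, and LiBr in acetone replaces both triflates by addition–elimination at C4 and C4′; the route is rejoined at 13.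

**Step 9.** Most likely to go wrong: over-bromination (second butyl group or a second bromine on Cα), loss of HBr at 80 °C, and opening of ring C from the allyl radical, whose spin density at C4′ lies next to the strained spiro carbon. Fallback: a halogen-free allylic oxidation that runs near room temperature, where the unimolecular ring opening is slower relative to trapping. It sets out from 13: t-BuOOH with catalytic Rh2(cap)4 (dirhodium tetrakis(caprolactamate), Rh2(C6H10NO)4) in ClCH2CH2Cl at 23–40 °C oxidises one allylic methylene directly to the ketone. The route is rejoined at 16, two steps are saved, and no new compound is made.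

**Step 12.** Most likely to go wrong: conjugate delivery of hydride to C4′ with loss of bromide, because the ketone makes C3′=C4′ a doubly activated acceptor; hydrolytic substitution of that bromine while 16 is handled; insufficient face selection. Fallback: the ketone is avoided. It sets out from 15: the two Cα epimers are separated by chromatography. The (R)-epimer is 17 and is acetylated as in step 13. The (S)-epimer F8 is converted directly into the acetate by Mitsunobu reaction with acetic acid (PPh3, diisopropyl azodicarboxylate), which inverts Cα. The route is rejoined at 17 and at 18.

## Further compounds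

F1 | step 8 | di-tert-butyl (2E,2′E)-3,3′-(trans-3,4-dibromocyclobut-1-ene-1,2-diyl)bis(3-bromo-2-butylprop-2-enoate), racemate (both enantiomers written) | CCCC/C(C(=O)OC(C)(C)C)=C(\Br)C1=C([C@@H](Br)[C@@H]1Br)/C(Br)=C(\C(=O)OC(C)(C)C)CCCC.CCCC/C(C(=O)OC(C)(C)C)=C(\Br)C1=C([C@H](Br)[C@H]1Br)/C(Br)=C(\C(=O)OC(C)(C)C)CCCC
F2 | step 8 | tert-butyl ester of 12, racemate (both enantiomers written) | CCCCC1=C(Br)[C@@]2(OC1=O)[C@@H](Br)C=C2/C(Br)=C(\C(=O)OC(C)(C)C)CCCC.CCCCC1=C(Br)[C@]2(OC1=O)[C@H](Br)C=C2/C(Br)=C(\C(=O)OC(C)(C)C)CCCC
F3 | step 8 | racemate of 13 (both enantiomers written) | CCCCC1=C(Br)[C@@]2(OC1=O)[C@@H](Br)[C@H](Br)[C@@]21OC(=O)C(CCCC)=C1Br.CCCCC1=C(Br)[C@]2(OC1=O)[C@H](Br)[C@@H](Br)[C@]21OC(=O)C(CCCC)=C1Br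
F4 | step 5 | tricarbonyl{η4-di-tert-butyl (2E,2′E)-3,3′-(cyclobuta-1,3-diene-1,2-diyl)bis[2-butyl-3-(4-methylphenylsulfonyloxy)prop-2-enoate]}iron | CCCC/C(C(=O)OC(C)(C)C)=C(\OS(=O)(=O)c1ccc(C)cc1)C2=C(C=C2)/C(OS(=O)(=O)c3ccc(C)cc3)=C(\C(=O)OC(C)(C)C)CCCC.[Fe].[C-]#[O+].[C-]#[O+].[C-]#[O+]
F5 | step 5 | tricarbonyl{η4-di-tert-butyl (2E,2′E)-3,3′-(cyclobuta-1,3-diene-1,2-diyl)bis[2-butyl-3-(trimethylstannyl)prop-2-enoate]}iron | CCCC/C(C(=O)OC(C)(C)C)=C(\[Sn](C)(C)C)C1=C(C=C1)/C([Sn](C)(C)C)=C(\C(=O)OC(C)(C)C)CCCC.[Fe].[C-]#[O+].[C-]#[O+].[C-]#[O+]
F6 | step 6 | tricarbonyl{η4-(2E,2′E)-3,3′-(cyclobuta-1,3-diene-1,2-diyl)bis[2-butyl-3-(trifluoromethylsulfonyloxy)prop-2-enoic acid]}iron | CCCC/C(C(=O)O)=C(\OS(=O)(=O)C(F)(F)F)C1=C(C=C1)/C(OS(=O)(=O)C(F)(F)F)=C(\C(=O)O)CCCC.[Fe].[C-]#[O+].[C-]#[O+].[C-]#[O+]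
F7 | step 6 | analogue of 13 with trifluoromethylsulfonyloxy in place of bromine at C4 and C4′ | CCCCC1=C(OS(=O)(=O)C(F)(F)F)[C@@]2(OC1=O)[C@@H](Br)[C@H](Br)[C@@]21OC(=O)C(CCCC)=C1OS(=O)(=O)C(F)(F)F
F0 | step 9 | none | none
F8 | step 12 | (S)-Cα epimer of 17 | CCCCC1=C(Br)[C@@]2(OC1=O)[C@@H](Br)[C@H](Br)[C@@]21OC(=O)C([C@H](CCC)O)=C1Br
A1 | alternative 1 | dimethyl (1R,2R)-1,2-bis(tert-butyldimethylsilyloxy)cyclobut-3-ene-1,2-dicarboxylate | COC(=O)[C@@]1(O[Si](C)(C)C(C)(C)C)C=C[C@]1(O[Si](C)(C)C(C)(C)C)C(=O)OC
A2 | alternative 1 | dimethyl (3R,4R)-3,4-bis(tert-butyldimethylsilyloxy)thiolane-3,4-dicarboxylate 1,1-dioxide | COC(=O)[C@@]1(O[Si](C)(C)C(C)(C)C)CS(=O)(=O)C[C@]1(O[Si](C)(C)C(C)(C)C)C(=O)OC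
A3 | alternative 1 | dimethyl L-tartrate | COC(=O)[C@H](O)[C@@H](O)C(=O)OC
A4 | alternative 2 | methyl 4-(hexanoyloxy)-3-oxo-2-oxabicyclo[2.2.0]hex-5-ene-1-carboxylate | CCCCCC(=O)O[C@]12C=C[C@@]1(C(=O)OC)OC2=O
A5 | alternative 2 | methyl 3-(hexanoyloxy)-2-oxo-2H-pyran-6-carboxylate | CCCCCC(=O)OC1=CC=C(C(=O)OC)OC1=O
A6 | alternative 3 | dispiro cyclobutene bis-butenolide (target lacking the two ring bromines) | CCCCC1=C(Br)[C@@]2(OC1=O)C=C[C@@]21OC(=O)C([C@@H](CCC)OC(C)=O)=C1Br
A7 | alternative 3 | (E)-bifuranylidene dione carrying butyl and (R)-1-acetoxybutyl | CCCCC1=C(Br)/C(OC1=O)=C2\OC(=O)C([C@@H](CCC)OC(C)=O)=C2Br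
A8 | alternative 3 | acetylene | C#C
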